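## Structural features

The target 9 is a symmetric diarylmethane (C13H8Br4O4): two identical benzene rings joined through one sp3 carbon, the CH2 bridge, with no other ring or chain. In each ring C1 carries the bridge, C2 and C3 carry bromine, C4 and C5 carry hydroxyl, and only C6 carries hydrogen. The target has no stereocentre, so no neighbouring stereocentres have to be related. The fragile parts are the two catechols (taken to o-quinones by quinone oxidants, bromine, or air in base), the doubly benzylic CH2, and the four C–Br bonds, which rule out dissolving metals and catalytic hydrogenation late in the route. The real difficulty is not the skeleton but placing bromine on C2 and C3 while C6 stays free, and reaching the catechol oxidation level without overshooting it. The key step uses the fact that each ring divides into a two-carbon unit C1–C2 attached to the bridge carbon and a four-carbon unit C3–C4–C5–C6 with oxygen on its two inner carbons, that is, a vinyl group of a cross-conjugated dienone and a 2,3-dioxygenated buta-1,3-diene. The bridge carbon therefore enters as a ketone, which activates the dienophile, acidifies C1–H for the aromatisation and later steers the second bromine to C3. The cycloadduct does carry a stereocentre at C1 of each ring, but both are erased on aromatisation.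

## Logic of the disconnections

**9 ⇒ 8.** The four O–H bonds of 9 are traced back to four O–CH3 bonds. Free catechols would not survive the oxidant, the bromine or the strong acid used earlier, so they are carried as ethers and released together at the end. The gain is that the four phenols become inert spectators. The demand is an ether cleavage that leaves the C–Br bonds and the CH2 bridge untouched.

**8 ⇒ 7.** The two C–H bonds of the bridge carbon are traced back to a C=O. The carbonyl is what the ring-forming chemistry delivers, and it is kept as long as it is useful. The gain is a direct link to the ketone series. The demand is reduction of a diaryl ketone flanked by two ortho bromines to CH2 without C–Br cleavage, which points to hydride transfer to a cation and away from metals.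

**7 ⇒ 6.** The C2–Br and C3–Br bonds of both rings are cut, four C–Br bonds in all. The cut is made at the ketone stage, not after reduction. The first bromine goes to C2, para to the C5 oxygen, in either series. For the second, the carbonyl deactivates C6 (ortho to it) more than C3 (meta to it), the C2 bromine directs ortho to C3, and the aroyl group crowds C6. In the reduced series the bridge would be an activating alkyl group ortho to C6 and this bias would be lost. The gain is a halogen-free, symmetric precursor. The demand is complete fourfold substitution without ether cleavage.

**6 ⇒ 5.** No skeletal bond is cut; each arene is taken back to a cyclohexene by adding one hydrogen each at C1, C2, C3 and C6. This exposes the cyclohexene retron with the C4=C5 enediol double bond. The gain is that the rings can now come from a cycloaddition. The demand is an oxidant that removes four hydrogens per ring and then stops. This is secured by capping the oxygens as methyl ethers from the start, because a dimethoxyarene cannot go on to an o-quinone. A silyl-capped enediol would be desilylated and carried to the 1,2-dicarbonyl level by the same oxidant.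

**5 ⇒ 4 ⇒ 3 + two 1.** The C2–C3 and C6–C1 bonds of each ring are cut, four C–C bonds in two retro-[4+2] operations. These bonds join the two-carbon unit on the bridge to the four-carbon unit bearing both oxygens. The gain is the largest of the route: both rings and the whole C13 skeleton fall apart into one C5 and two C4 acyclic pieces. The demands are complete double addition and suppression of polymerisation. There is no regiochemical demand because 1 is symmetric, and the two C1 stereocentres need no control.

**3 ⇒ 2.** The two C=C bonds of 3 are traced back to H–C–C–Cl units. 3 polymerises on storage, while 2 is a stable latent form. The gain is a storable starting material. The demand is a base strong enough for twofold loss of HCl but not nucleophilic toward the enone, and a release rate matched to the cycloaddition.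

## Other disconnections considered

**Alternative 1:** The cut is at the two C1–C(bridge) bonds. The bridge carbon would come from ethyl formate A2 and each fully substituted ring from 2,3-dibromo-1-iodo-4,5-dimethoxybenzene A1 after iodine–magnesium exchange. Two additions to A2 would give bis(2,3-dibromo-4,5-dimethoxyphenyl)methanol A3; no ring is formed.
- In its favour: every substituent is in place before the coupling, so the bromine pattern is settled beforehand. On this point it is better than the chosen plan, which relies on directing effects in step 3.
- In its favour: A3 is only a deoxygenation and an ether cleavage from 9 (the reaction types of steps 4 and 5). That is two steps after its key step against four here, so it is also better on that count.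
- Against it: A1 is not a stock compound. Its preparation means placing two adjacent bromines and an iodine around a dimethoxyarene, the same regiochemical problem on a substrate without a carbonyl to help, and would add several steps.
- Against it: an arylmagnesium with an ortho bromine can expel magnesium halide to an aryne on warming, the exchange must pick iodine over two bromines, and the second addition meets a hindered ortho-substituted aldehyde.
- Comparison: structurally it forms two C–C bonds and no ring, while the chosen step forms four C–C bonds and both rings from acyclic pieces. Mechanistically it is cryogenic polar organometallic chemistry against a thermal pericyclic reaction. Overall length should be similar or somewhat longer once A1 is counted.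

**Alternative 2:** The cut is at C3–C4 and C5–C6 of each ring. The two oxygenated carbons would come from vinylene carbonate A5 and the other four ring carbons, with the bridge already attached, from 3,5-dimethylidenehepta-1,6-diene A4. Two thermal [4+2] reactions would give 5,5'-methylenebis(cis-3a,4,7,7a-tetrahydro-1,3-benzodioxol-2-one) A6.
- In its favour: the bridge is already CH2, so no step like step 4 is needed; here it is better.
- In its favour: the cyclic carbonate is more robust than the enol ethers of 5, also better.
- Equal: it builds two rings and four C–C bonds, and its stereocentres (four against two) are likewise destroyed later.
- Against it: A4 is a skipped bis-diene that is not purchasable and is prone to polymerisation. A5 is a sluggish dienophile that needs prolonged heating at high temperature, just the conditions A4 tolerates least.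
- Against it: A6 has its oxygens on sp3 carbons. Aromatisation would need carbonate hydrolysis, oxidation of a secondary diol and a further dehydrogenation, then protection of the catechol before bromination.
- Against it: with no carbonyl on the bridge, nothing steers the second bromine away from C6.
- Comparison: the two plans divide each ring in complementary ways and are mechanistically alike. The chosen plan should be clearly shorter and has the better regiocontrol element.

**Alternative 3:** The cut is at the C4–C5 bond of each ring. Tetramethyl 3,3'-methylenedihexanedioate A7 would be reduced with sodium metal in the presence of a chlorosilane trap (acyloin condensation with silyl trapping) to give bis[3,4-bis(trimethylsilyloxy)cyclohex-3-en-1-yl]methane A8.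
- In its favour: acyloin closure of adipate-type diesters to six-membered rings is dependable, and the bridge is already CH2 (better than the chosen plan on that point).
- Equal: A8 has its rings at the same oxidation level as 5 and is likewise a stereochemically irrelevant mixture.
- Against it: the key step forms only two C–C bonds. The whole carbon chain must be assembled beforehand in A7, which is not purchasable and would cost several steps.
- Against it: four ester groups can pair wrongly (a seven-membered acyloin between the two adipate units is conceivable).
- Against it: molten sodium in hot toluene with a chlorosilane is the most hazardous operation of the four plans.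
- Against it: the silyl enediol ethers of A8 are moisture-sensitive and tend to give 1,2-diones, not arenes, on oxidation. A8 also lacks the ketone that acidifies C1–H in 5 and directs the bromination of 6.
- Comparison: radical-anion ester coupling against cycloaddition. The chosen plan is shorter, safer and better controlled; the alternative wins only on the oxidation level of the bridge.

Key step: step 1

**Remarks on the chemistry**

- Assumption: 1 and 2 are taken as purchasable, and 3 is never isolated.
- The enediol oxygens are carried as methyl ethers and not as trimethylsilyl ethers. The diene skeleton, the bonds formed and the rings closed are unchanged. A bis(silyl) enediol ether adduct would be hydrolytically labile and, on quinone oxidation, would be desilylated and carried to the 1,2-diketone or o-quinone level. A free catechol, if formed, would itself be oxidised by the same reagent. The methyl ethers stop the oxidation at the arene and survive until the final deprotection.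
- The cycloadduct 5 is not free of stereocentres. C1 of each ring is stereogenic, so 5 should form as a meso/racemic mixture. This is harmless because both centres become sp2 in step 2.
- Bromination is placed before the reduction of the bridge carbonyl, for the directing reasons given above.

## Steps

Step 1
Reactants: 1 2,3-dimethoxybuta-1,3-diene; 2 1,5-dichloropentan-3-one
Product: 5 bis(3,4-dimethoxycyclohex-3-en-1-yl)methanone (meso/racemic mixture), via penta-1,4-dien-3-one 3 (not isolated), via 3,4-dimethoxycyclohex-3-enyl vinyl ketone 4 (not isolated)
Conditions: 1 (3 equiv), i-Pr2NEt (2.5 equiv), BHT (cat.), PhMe, 105 °C (sealed vessel), 2 added slowly over several hours; filtration, NaHCO3 wash, Et3N-deactivated silica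
Reagents that add atoms: none
Why: The hindered amine removes HCl twice from 2 by E1cB elimination and so releases dienone 3 at a low stationary concentration. Each vinyl group of 3 then undergoes a concerted, suprafacial [4+2] cycloaddition of normal electron demand with the electron-rich s-cis diene 1; the closest known reaction type is the Diels–Alder reaction of 2,3-dialkoxy- and 2,3-bis(silyloxy)butadienes with vinyl ketones. The first cycloaddition gives 4, whose remaining vinyl group is still conjugated to the carbonyl and reacts as an ordinary alkyl vinyl ketone with a second molecule of 1. Each six-membered ring is thus closed by an intermolecular two-component cycloaddition that forms C2–C3 and C6–C1 at once, not by cyclisation of a chain. Because 1 is symmetrically substituted, neither ring has a regiochemical choice. The only new stereocentres are C1 of each ring; nothing controls them, 5 should form as meso and racemic isomers, and this is irrelevant because both centres are flattened in step 2. The selectivity needed is double over single addition and cycloaddition over polymerisation or hetero-Diels–Alder reaction of an enone with an enol ether double bond; excess 1, slow release of 3, a radical inhibitor and the absence of Lewis acid should secure it. The excess amine keeps the medium basic, so the acid-labile enol ethers of 1, 4 and 5 should survive.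

Step 2
Reactants: 5 bis(3,4-dimethoxycyclohex-3-en-1-yl)methanone
Product: 6 bis(3,4-dimethoxyphenyl)methanone
Conditions: DDQ (4.5 equiv), dry PhMe, 90 °C, Ar
Reagents that add atoms: none
Why: Quinone dehydrogenation of a hydroaromatic enol ether: hydride abstraction from an allylic CH2 next to the enol ether gives a methoxy-stabilised allyl cation, proton loss (at C1, acidified by the ketone) gives a dienol ether, and a second hydride/proton loss gives the arene. The methyl ethers should stop the oxidation at the dimethoxyarene since no o-quinone can form, and both C1 stereocentres disappear.

Step 3
Reactants: 6 bis(3,4-dimethoxyphenyl)methanone
Product: 7 bis(2,3-dibromo-4,5-dimethoxyphenyl)methanone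
Conditions: Br2 (6 equiv), Fe powder (0.1 equiv), AcOH, 25 → 60 °C
Reagents that add atoms: bromine, BrBr
Why: Electrophilic aromatic bromination; the first bromine on each ring should enter C2, para to the C5 methoxy group. The second should enter C3 (ortho to the C4 methoxy group and to the C2 bromine, meta to the carbonyl) and not C6, which is ortho to the deactivating carbonyl and shielded by the aroyl group; FeBr3 formed in the flask supplies the electrophilic strength for this slower substitution.

Step 4
Reactants: 7 bis(2,3-dibromo-4,5-dimethoxyphenyl)methanone
Product: 8 bis(2,3-dibromo-4,5-dimethoxyphenyl)methane
Conditions: Et3SiH (5 equiv), CF3CO2H/CH2Cl2 (1:1), 0 → 40 °C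
Reagents that add atoms: none
Why: Ionic hydrogenation: the protonated ketone accepts hydride to give the benzhydrol, which ionises to a benzhydryl cation stabilised by the para C4 methoxy groups and accepts a second hydride. No metal or radical is involved, so the four C–Br bonds should be untouched.

Step 5
Reactants: 8 bis(2,3-dibromo-4,5-dimethoxyphenyl)methane
Product: 9 bis(2,3-dibromo-4,5-dihydroxyphenyl)methane
Conditions: BBr3 (8 equiv), CH2Cl2, −78 °C → rt; then H2O, 0 °C, acidic work-up under Ar
Reagents that add atoms: none
Why: Lewis-acid cleavage of aryl methyl ethers: boron coordinates to oxygen, bromide attacks the methyl group in an SN2 step, and the aryl borates are hydrolysed on work-up. Aryl bromides and the CH2 bridge are inert to BBr3, and an acidic, air-free work-up protects the catechols.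

## Compound list

1 | 2,3-dimethoxybuta-1,3-diene | C=C(OC)C(=C)OC | starting material
2 | 1,5-dichloropentan-3-one | ClCCC(=O)CCCl | starting material
3 | penta-1,4-dien-3-one | C=CC(=O)C=C | intermediate
4 | 1-(3,4-dimethoxycyclohex-3-en-1-yl)prop-2-en-1-one (racemic) | C=CC(=O)C1CCC(OC)=C(OC)C1 | intermediate
5 | bis(3,4-dimethoxycyclohex-3-en-1-yl)methanone (meso and racemic isomers) | O=C(C1CCC(OC)=C(OC)C1)C1CCC(OC)=C(OC)C1 | intermediate
6 | bis(3,4-dimethoxyphenyl)methanone | COc1ccc(cc1OC)C(=O)c1ccc(OC)c(OC)c1 | intermediate
7 | bis(2,3-dibromo-4,5-dimethoxyphenyl)methanone | COc1cc(C(=O)c2cc(OC)c(OC)c(Br)c2Br)c(Br)c(Br)c1OC | intermediate
8 | bis(2,3-dibromo-4,5-dimethoxyphenyl)methane | COc1cc(Cc2cc(OC)c(OC)c(Br)c2Br)c(Br)c(Br)c1OC | intermediate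
9 | bis(2,3-dibromo-4,5-dihydroxyphenyl)methane | Oc1cc(Cc2cc(O)c(O)c(Br)c2Br)c(Br)c(Br)c1O | target

## Step count and least certain steps

Total step count: 5. Longest linear sequence: 5 steps (2 → 5 → 6 → 7 → 8 → 9).

**Step 1 (key step).** The most likely failure is polymerisation of the dienone as it is released, or a stop after the first cycloaddition, because elimination and cycloaddition run at unmatched rates. Hetero-Diels–Alder reaction of an enone with an enol ether double bond and acid-induced enol ether hydrolysis on work-up are lesser risks. The fallback avoids the free dienone by building the two rings one after the other; it sets out from 1 and comes back to the route at 5. Compound 1 is heated with acrolein (PhMe, BHT, 80 °C) to give 3,4-dimethoxycyclohex-3-ene-1-carbaldehyde F1. Addition of CH2=CHMgBr (THF, −78 °C) gives 1-(3,4-dimethoxycyclohex-3-en-1-yl)prop-2-en-1-ol F2. Oxidation with MnO2 (CH2Cl2, rt) gives 4, this time isolated, and heating 4 with one further equivalent of 1 (PhMe, 105 °C) gives 5.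

**Step 2.** The dehydrogenation may stall at a dihydroarene stage on one ring. Cationic intermediates may be captured by traces of water, leading to methoxy ketones and then phenols, or may form covalent adducts with the quinone. The fallback replaces stoichiometric hydride abstraction by heterogeneous catalytic dehydrogenation, which has no cationic intermediates. It sets out from 5 and comes back at 6: heating 5 with Pd/C (10 wt % Pd) in refluxing mesitylene under an argon sweep removes hydrogen as H2. No new compound arises on this path.

**Step 3.** The substitution may stop after one bromine per ring, some attack may occur at C6, and HBr may cleave an ether and so misdirect further bromination. The fallback uses a free phenol as the directing group; it sets out from 6 and comes back to the route at 9. The methoxy group para to the carbonyl on each ring is cleaved selectively by NaSEt (DMF, 130 °C), because its phenoxide is the one conjugated with the ketone, giving bis(4-hydroxy-3-methoxyphenyl)methanone F3. Bromination (Br2, Fe powder, AcOH) should then go first ortho to the phenol at C3 and then to C2, para to the remaining methoxy group, giving bis(2,3-dibromo-4-hydroxy-5-methoxyphenyl)methanone F4. Ionic hydrogenation as in step 4 gives bis(2,3-dibromo-4-hydroxy-5-methoxyphenyl)methane F5, and BBr3 as in step 5 gives 9.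

**Step 4.** Protonation of the twisted, electron-poor, doubly ortho-substituted ketone may be too unfavourable, so that the reduction stalls at the ketone or at the carbinol/trifluoroacetate stage. The fallback separates carbonyl reduction from deoxygenation; it sets out from 7 and comes back at 8. NaBH4 (THF/MeOH, 0 °C → rt) reduces 7 to bis(2,3-dibromo-4,5-dimethoxyphenyl)methanol F6 (the same compound as A3). This carbinol ionises much more readily than the protonated ketone and is deoxygenated with Et3SiH and BF3·OEt2 (CH2Cl2, 0 °C) to 8.

## Further compounds

F1 | step 1 | 3,4-dimethoxycyclohex-3-ene-1-carbaldehyde (racemic) | O=CC1CCC(OC)=C(OC)C1
F2 | step 1 | 1-(3,4-dimethoxycyclohex-3-en-1-yl)prop-2-en-1-ol (mixture of diastereomers) | C=CC(O)C1CCC(OC)=C(OC)C1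
F0 | step 2 | none | none
F3 | step 3 | bis(4-hydroxy-3-methoxyphenyl)methanone | COc1cc(ccc1O)C(=O)c1ccc(O)c(OC)c1
F4 | step 3 | bis(2,3-dibromo-4-hydroxy-5-methoxyphenyl)methanone | COc1cc(C(=O)c2cc(OC)c(O)c(Br)c2Br)c(Br)c(Br)c1O
F5 | step 3 | bis(2,3-dibromo-4-hydroxy-5-methoxyphenyl)methane | COc1cc(Cc2cc(OC)c(O)c(Br)c2Br)c(Br)c(Br)c1O
F6 | step 4 | bis(2,3-dibromo-4,5-dimethoxyphenyl)methanol | COc1cc(C(O)c2cc(OC)c(OC)c(Br)c2Br)c(Br)c(Br)c1OC
A1 | alternative 1 | 2,3-dibromo-1-iodo-4,5-dimethoxybenzene | COc1cc(I)c(Br)c(Br)c1OC
A2 | alternative 1 | ethyl formate | CCOC=O
A3 | alternative 1 | bis(2,3-dibromo-4,5-dimethoxyphenyl)methanol | COc1cc(C(O)c2cc(OC)c(OC)c(Br)c2Br)c(Br)c(Br)c1OC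
A4 | alternative 2 | 3,5-dimethylidenehepta-1,6-diene | C=CC(=C)CC(=C)C=C
A5 | alternative 2 | vinylene carbonate (1,3-dioxol-2-one) | O=C1OC=CO1
A6 | alternative 2 | 5,5'-methylenebis(cis-3a,4,7,7a-tetrahydro-1,3-benzodioxol-2-one) (one of two cis,cis diastereomers) | O=C1O[C@@H]2CC=C(CC3=CC[C@@H]4OC(=O)O[C@@H]4C3)C[C@@H]2O1
A7 | alternative 3 | tetramethyl 3,3'-methylenedihexanedioate | COC(=O)CCC(CC(=O)OC)CC(CC(=O)OC)CCC(=O)OC
A8 | alternative 3 | bis[3,4-bis(trimethylsilyloxy)cyclohex-3-en-1-yl]methane (mixture of diastereomers) | C[Si](C)(C)OC1=C(O[Si](C)(C)C)CC(CC2CCC(O[Si](C)(C)C)=C(O[Si](C)(C)C)C2)CC1
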